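The bond cut on which everything rests opens ring C at three bonds: C4a–C4, C4–C3 and O1–C2. The feature used is that the ketone carbon C4 is flanked by C4a of ring A and by C3, which carries ring B, while the ring oxygen O1 sits on C8a next to C4a. In one operation a palladium-catalysed carbonylative Suzuki–Miyaura coupling joins an ortho-iodophenol, carbon monoxide and a 1-arylvinylboronate to an α-aryl enone, whose phenoxide closes ring C by conjugate addition to give the isoflavanone. The precursors are 2-iodo-3-methoxy-5-(triisopropylsilyloxy)phenol and the pinacol 1-arylvinylboronate of TIPS-protected 8-hydroxy-2,2-dimethylchromene. Dehydrogenation and desilylation finish the target.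

Key step: step 9

Assumption: the target is taken exactly as drawn (5-OMe, free 7-OH and free chromene 8-OH, no stereocentre), so the C3 centre of the isoflavanone is made racemic on purpose.

**Route**

Step 1
Reactants: 1 3,5-dimethoxyphenol
Product: 2 (3,5-dimethoxyphenoxy)triisopropylsilane
Conditions: TIPSCl, imidazole, DMF, rt
Reagents that add atoms: triisopropylsilyl chloride, CC(C)[Si](Cl)(C(C)C)C(C)C
Why: Standard imidazole-mediated silylation of the only phenol, which installs a bulky, weakly coordinating silyloxy group that should not direct the metalation of step 2.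

Step 2
Reactants: 2 (3,5-dimethoxyphenoxy)triisopropylsilane
Product: 4 (4-iodo-3,5-dimethoxyphenoxy)triisopropylsilane, via aryllithium 3 (not isolated)
Conditions: n-BuLi, THF, 0 °C to rt; then I2, −78 °C to rt
Reagents that add atoms: iodine, II
Why: Directed ortho-metalation should occur at the one carbon flanked by two coordinating methoxy groups (the lithium is never ortho to the silyloxy group, so no silyl migration can follow), and iodine quenches the aryllithium.

Step 3
Reactants: 4 (4-iodo-3,5-dimethoxyphenoxy)triisopropylsilane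
Product: 6 2-iodo-3-methoxy-5-(triisopropylsilyloxy)phenol, via aryloxydibromoborane 5 (not isolated)
Conditions: BBr3 (1.05 equiv), CH2Cl2, −78 to −20 °C; then aq NaHCO3, 0 °C
Reagents that add atoms: none
Why: BBr3 ether cleavage with one equivalent at low temperature: the two methoxy groups are equivalent, the first aryloxyborane deactivates the ring toward a second cleavage, the hindered and weakly basic silyloxy oxygen is not engaged, and the bicarbonate quench keeps HBr away from the electron-rich C–I bond.

Step 4
Reactants: 7 1-(3,4-dihydroxyphenyl)ethanone; 8 3-chloro-3-methylbut-1-yne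
Product: 9 1-[3-hydroxy-4-(2-methylbut-3-yn-2-yloxy)phenyl]ethanone
Conditions: DBU (1.05 equiv), CuCl2·2H2O (0.5 mol%), MeCN, 0 °C to rt
Reagents that add atoms: none
Why: The 4-OH, para to the acetyl group, is the more acidic phenol and should be alkylated selectively as its DBU salt in the copper-catalysed O-propargylation with a tertiary propargylic chloride, the usual entry to aryl 1,1-dimethylpropargyl ethers of electron-poor phenols.

Step 5
Reactants: 9 1-[3-hydroxy-4-(2-methylbut-3-yn-2-yloxy)phenyl]ethanone
Product: 11 1-(8-hydroxy-2,2-dimethyl-2H-chromen-6-yl)ethanone, via allenylphenol 10 (not isolated)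
Conditions: N,N-diethylaniline, 185 °C
Reagents that add atoms: none
Why: Aromatic propargyl Claisen rearrangement to the only free ortho carbon (C5 of the acetophenone), then enolisation, 1,5-hydrogen shift and 6π oxa-electrocyclisation, is the classical thermal route to 2,2-dimethyl-2H-chromenes.

Step 6
Reactants: 11 1-(8-hydroxy-2,2-dimethyl-2H-chromen-6-yl)ethanone
Product: 12 1-[2,2-dimethyl-8-(triisopropylsilyloxy)-2H-chromen-6-yl]ethanone
Conditions: TIPSCl, imidazole, DMF, rt to 40 °C
Reagents that add atoms: triisopropylsilyl chloride, CC(C)[Si](Cl)(C(C)C)C(C)C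
Why: Standard silylation of the remaining phenol, to which the aryl ketone and the chromene double bond are inert.

Step 7
Reactants: 12 1-[2,2-dimethyl-8-(triisopropylsilyloxy)-2H-chromen-6-yl]ethanone
Product: 14 1-[2,2-dimethyl-8-(triisopropylsilyloxy)-2H-chromen-6-yl]vinyl trifluoromethanesulfonate, via potassium enolate 13 (not isolated)
Conditions: KN(SiMe3)2, THF, −78 °C; then PhNTf2, −78 to 0 °C
Reagents that add atoms: N-phenylbis(trifluoromethanesulfonimide), O=S(=O)(N(c1ccccc1)S(=O)(=O)C(F)(F)F)C(F)(F)F
Why: Deprotonation of the methyl ketone and O-triflation of the enolate is the standard preparation of 1-arylvinyl triflates and should leave the silyl ether and the chromene untouched.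

Step 8
Reactants: 14 1-[2,2-dimethyl-8-(triisopropylsilyloxy)-2H-chromen-6-yl]vinyl trifluoromethanesulfonate
Product: 15 2-{1-[2,2-dimethyl-8-(triisopropylsilyloxy)-2H-chromen-6-yl]vinyl}-4,4,5,5-tetramethyl-1,3,2-dioxaborolane
Conditions: B2pin2, PdCl2(PPh3)2 (3 mol%), PPh3 (6 mol%), KOPh, toluene, 50 °C
Reagents that add atoms: bis(pinacolato)diboron, CC1(C)OB(B2OC(C)(C)C(C)(C)O2)OC1(C)C
Why: Miyaura borylation of an alkenyl triflate, in which the weak phenoxide base allows boron-to-palladium transfer but does not activate the product boronate for a second coupling.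

Step 9
Reactants: 6 2-iodo-3-methoxy-5-(triisopropylsilyloxy)phenol; 15 2-{1-[2,2-dimethyl-8-(triisopropylsilyloxy)-2H-chromen-6-yl]vinyl}-4,4,5,5-tetramethyl-1,3,2-dioxaborolane (1.3 equiv); 16 carbon monoxide
Product: 18 racemic 3-[2,2-dimethyl-8-(triisopropylsilyloxy)-2H-chromen-6-yl]-5-methoxy-7-(triisopropylsilyloxy)chroman-4-one, via enone 17 (not isolated)
Conditions: Pd(OAc)2 (5 mol%), di(1-adamantyl)-n-butylphosphine (10 mol%), K2CO3 (3 equiv), H2O (3 equiv), CO (5 bar), anisole, 80 °C
Reagents that add atoms: none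
Why: Zerovalent palladium, formed from Pd(OAc)2 and the phosphine, adds oxidatively to the C–I bond of 6 and takes up CO by migratory insertion; the acyl complex of divalent palladium then receives the 1-arylvinyl group from the carbonate-activated boronate 15, and reductive elimination releases enone 17, so that C4a–C4 and C4–C3 are made. The closest known reaction type is the carbonylative Suzuki–Miyaura coupling of aryl iodides with organoboron reagents, run here on a 2-iodophenol as in the carbonylative annulations that give chromanones and flavones. Ring C closes by a 6-endo-trig oxa-Michael addition of the O1 phenoxide to the methylene terminus of 17 (O1–C2), the closure by which 2'-hydroxy-α-methylenedeoxybenzoins are known to give isoflavanones. The C3 stereocentre is created when the resulting enolate is protonated; nothing controls it and 18 is racemic, which is harmless because C3 becomes trigonal again in step 10. Two selectivities are needed, CO insertion before vinyl transfer and capture of the acyl complex by boron instead of by a phenoxide oxygen: the OH and OMe groups on both sides of the C–I bond retard transmetalation at the crowded arylpalladium stage, while CO pressure, the bulky electron-rich phosphine and the excess of 15 favour the acyl pathway.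

Step 10
Reactants: 18 racemic 3-[2,2-dimethyl-8-(triisopropylsilyloxy)-2H-chromen-6-yl]-5-methoxy-7-(triisopropylsilyloxy)chroman-4-one
Product: 19 3-[2,2-dimethyl-8-(triisopropylsilyloxy)-2H-chromen-6-yl]-5-methoxy-7-(triisopropylsilyloxy)-4H-chromen-4-one
Conditions: DDQ (1.5 equiv), 1,4-dioxane, 90 °C
Reagents that add atoms: none
Why: DDQ dehydrogenation of an isoflavanone through its readily formed enol (C3–H is benzylic and α to the ketone) is the standard conversion into the isoflavone, while the 2,2-dimethylchromene offers no allylic hydrogen and the silyl ethers keep the phenols from oxidation.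

Step 11
Reactants: 19 3-[2,2-dimethyl-8-(triisopropylsilyloxy)-2H-chromen-6-yl]-5-methoxy-7-(triisopropylsilyloxy)-4H-chromen-4-one
Product: 20 7-hydroxy-3-(8-hydroxy-2,2-dimethyl-2H-chromen-6-yl)-5-methoxy-4H-chromen-4-one (glycyrrhizaisoflavone B)
Conditions: Bu4NF (2.4 equiv), AcOH (2.4 equiv), THF, 0 °C to rt
Reagents that add atoms: none
Why: Fluoride-mediated desilylation should cleave both aryl silyl ethers, and the acetic acid buffer keeps the base-sensitive pyranone ring away from free phenoxide and hydroxide.

**Compound list**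

1 | 3,5-dimethoxyphenol | COc1cc(O)cc(OC)c1 | starting material
2 | (3,5-dimethoxyphenoxy)triisopropylsilane | COc1cc(O[Si](C(C)C)(C(C)C)C(C)C)cc(OC)c1 | intermediate
3 | [2,6-dimethoxy-4-(triisopropylsilyloxy)phenyl]lithium | [Li]c1c(OC)cc(O[Si](C(C)C)(C(C)C)C(C)C)cc1OC | intermediate
4 | (4-iodo-3,5-dimethoxyphenoxy)triisopropylsilane | COc1cc(O[Si](C(C)C)(C(C)C)C(C)C)cc(OC)c1I | intermediate
5 | dibromo[2-iodo-3-methoxy-5-(triisopropylsilyloxy)phenoxy]borane | COc1cc(O[Si](C(C)C)(C(C)C)C(C)C)cc(OB(Br)Br)c1I | intermediate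
6 | 2-iodo-3-methoxy-5-(triisopropylsilyloxy)phenol | COc1cc(O[Si](C(C)C)(C(C)C)C(C)C)cc(O)c1I | intermediate
7 | 1-(3,4-dihydroxyphenyl)ethanone | CC(=O)c1ccc(O)c(O)c1 | starting material
8 | 3-chloro-3-methylbut-1-yne | CC(C)(Cl)C#C | starting material
9 | 1-[3-hydroxy-4-(2-methylbut-3-yn-2-yloxy)phenyl]ethanone | CC(=O)c1ccc(OC(C)(C)C#C)c(O)c1 | intermediate
10 | 1-[3,4-dihydroxy-5-(3-methylbuta-1,2-dien-1-yl)phenyl]ethanone | CC(=O)c1cc(O)c(O)c(C=C=C(C)C)c1 | intermediate
11 | 1-(8-hydroxy-2,2-dimethyl-2H-chromen-6-yl)ethanone | CC(=O)c1cc(O)c2OC(C)(C)C=Cc2c1 | intermediate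
12 | 1-[2,2-dimethyl-8-(triisopropylsilyloxy)-2H-chromen-6-yl]ethanone | CC(=O)c1cc(O[Si](C(C)C)(C(C)C)C(C)C)c2OC(C)(C)C=Cc2c1 | intermediate
13 | potassium 1-[2,2-dimethyl-8-(triisopropylsilyloxy)-2H-chromen-6-yl]ethenolate | [K+].C=C([O-])c1cc(O[Si](C(C)C)(C(C)C)C(C)C)c2OC(C)(C)C=Cc2c1 | intermediate
14 | 1-[2,2-dimethyl-8-(triisopropylsilyloxy)-2H-chromen-6-yl]vinyl trifluoromethanesulfonate | C=C(OS(=O)(=O)C(F)(F)F)c1cc(O[Si](C(C)C)(C(C)C)C(C)C)c2OC(C)(C)C=Cc2c1 | intermediate
15 | 2-{1-[2,2-dimethyl-8-(triisopropylsilyloxy)-2H-chromen-6-yl]vinyl}-4,4,5,5-tetramethyl-1,3,2-dioxaborolane | C=C(B1OC(C)(C)C(C)(C)O1)c1cc(O[Si](C(C)C)(C(C)C)C(C)C)c2OC(C)(C)C=Cc2c1 | intermediate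
16 | carbon monoxide | [C-]#[O+] | starting material
17 | 2-[2,2-dimethyl-8-(triisopropylsilyloxy)-2H-chromen-6-yl]-1-[2-hydroxy-6-methoxy-4-(triisopropylsilyloxy)phenyl]prop-2-en-1-one | C=C(C(=O)c1c(O)cc(O[Si](C(C)C)(C(C)C)C(C)C)cc1OC)c1cc(O[Si](C(C)C)(C(C)C)C(C)C)c2OC(C)(C)C=Cc2c1 | intermediate
18 | racemic 3-[2,2-dimethyl-8-(triisopropylsilyloxy)-2H-chromen-6-yl]-5-methoxy-7-(triisopropylsilyloxy)chroman-4-one | COc1cc(O[Si](C(C)C)(C(C)C)C(C)C)cc2OCC(c3cc(O[Si](C(C)C)(C(C)C)C(C)C)c4c(c3)C=CC(C)(C)O4)C(=O)c12 | intermediate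
19 | 3-[2,2-dimethyl-8-(triisopropylsilyloxy)-2H-chromen-6-yl]-5-methoxy-7-(triisopropylsilyloxy)-4H-chromen-4-one | COc1cc(O[Si](C(C)C)(C(C)C)C(C)C)cc2occ(-c3cc(O[Si](C(C)C)(C(C)C)C(C)C)c4c(c3)C=CC(C)(C)O4)c(=O)c12 | intermediate
20 | 7-hydroxy-3-(8-hydroxy-2,2-dimethyl-2H-chromen-6-yl)-5-methoxy-4H-chromen-4-one (glycyrrhizaisoflavone B) | COc1cc(O)cc2occ(-c3cc(O)c4c(c3)C=CC(C)(C)O4)c(=O)c12 | target

**Step count and risks**

Total step count: 11 (steps 1–3 for the ring A partner, steps 4–8 for the ring B partner, steps 9–11 from the coupling to the target). Longest linear sequence: 8 steps (7 to 20 through steps 4–11).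

Steps most likely to fail:

1. Step 9. Vinyl transfer to the arylpalladium species may outrun CO uptake. The acylpalladium intermediate may also acylate a phenoxide oxygen instead of waiting for boron, and the carbonate may strip the silyl group para to the new ketone.
 Fallback (sets out from 2 and 15, comes back at 18): the aryllithium 3, generated as in step 2, is quenched with CO2 and acidified to give 2,6-dimethoxy-4-(triisopropylsilyloxy)benzoic acid F1. Oxalyl chloride with catalytic DMF in CH2Cl2 converts it into 2,6-dimethoxy-4-(triisopropylsilyloxy)benzoyl chloride F2. An anhydrous acyl Suzuki–Miyaura coupling of F2 with 15 (Pd(PPh3)4, Cs2CO3, toluene, 80 °C) should give 2-[2,2-dimethyl-8-(triisopropylsilyloxy)-2H-chromen-6-yl]-1-[2,6-dimethoxy-4-(triisopropylsilyloxy)phenyl]prop-2-en-1-one F3. BCl3 in CH2Cl2 at −78 °C then removes one of the two equivalent methyl groups ortho to the ketone under chelation control to give 17, which should close to 18 on stirring with Et3N. The C4a–C4 bond is thus made from a lithium reagent and CO2, so neither competing pathway of the palladium carbonylation can arise.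

2. Step 3. Both methyl ethers may be cleaved, or HBr may remove iodine from the very electron-rich ring while the Lewis acid is present.
 Fallback (sets out from 2, comes back at 6): the symmetric ether 2 is mono-demethylated before any iodine is present (BBr3, 1.0 equiv, CH2Cl2, −78 °C, bicarbonate quench) to give 3-methoxy-5-(triisopropylsilyloxy)phenol F4. F4 is then iodinated with NIS (1.0 equiv, CH2Cl2, −40 °C) at C2, the one ring position activated by all three oxygens and not shielded by the neighbouring TIPS group, to give 6. Regiocontrol then rests on sterics instead of on lithiation, so the crude product should be checked for the isomeric iodides before use.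

3. Step 4. Alkylation may occur at the 3-oxygen or at both oxygens, and the free neighbouring hydroxyl may add to the alkyne under base or copper.
 Fallback (sets out from 7, comes back at 12): selective 4-O-benzylation of 7 (benzyl bromide, K2CO3, 1.0 equiv each, DMF, rt), well established for 3,4-dihydroxyaryl carbonyl compounds, gives 1-[4-(benzyloxy)-3-hydroxyphenyl]ethanone F5. Silylation (TIPSCl, imidazole, DMF) gives 1-[4-(benzyloxy)-3-(triisopropylsilyloxy)phenyl]ethanone F6, and hydrogenolysis (H2, Pd/C, EtOAc, rt) gives 1-[4-hydroxy-3-(triisopropylsilyloxy)phenyl]ethanone F7. With a single free phenol left, propargylation with 8 (DBU, CuCl2·2H2O, MeCN, 0 °C) gives 1-[4-(2-methylbut-3-yn-2-yloxy)-3-(triisopropylsilyloxy)phenyl]ethanone F8. Heating F8 in o-dichlorobenzene at 170 °C effects the Claisen rearrangement and electrocyclisation and should deliver 12 directly, so that steps 5 and 6 are not needed.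

Further compounds
F1 | step 9 | 2,6-dimethoxy-4-(triisopropylsilyloxy)benzoic acid | COc1cc(O[Si](C(C)C)(C(C)C)C(C)C)cc(OC)c1C(=O)O
F2 | step 9 | 2,6-dimethoxy-4-(triisopropylsilyloxy)benzoyl chloride | COc1cc(O[Si](C(C)C)(C(C)C)C(C)C)cc(OC)c1C(Cl)=O
F3 | step 9 | 2-[2,2-dimethyl-8-(triisopropylsilyloxy)-2H-chromen-6-yl]-1-[2,6-dimethoxy-4-(triisopropylsilyloxy)phenyl]prop-2-en-1-one | C=C(C(=O)c1c(OC)cc(O[Si](C(C)C)(C(C)C)C(C)C)cc1OC)c1cc(O[Si](C(C)C)(C(C)C)C(C)C)c2OC(C)(C)C=Cc2c1
F4 | step 3 | 3-methoxy-5-(triisopropylsilyloxy)phenol | COc1cc(O)cc(O[Si](C(C)C)(C(C)C)C(C)C)c1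
F5 | step 4 | 1-[4-(benzyloxy)-3-hydroxyphenyl]ethanone | CC(=O)c1ccc(OCc2ccccc2)c(O)c1
F6 | step 4 | 1-[4-(benzyloxy)-3-(triisopropylsilyloxy)phenyl]ethanone | CC(=O)c1ccc(OCc2ccccc2)c(O[Si](C(C)C)(C(C)C)C(C)C)c1
F7 | step 4 | 1-[4-hydroxy-3-(triisopropylsilyloxy)phenyl]ethanone | CC(=O)c1ccc(O)c(O[Si](C(C)C)(C(C)C)C(C)C)c1
F8 | step 4 | 1-[4-(2-methylbut-3-yn-2-yloxy)-3-(triisopropylsilyloxy)phenyl]ethanone | CC(=O)c1ccc(OC(C)(C)C#C)c(O[Si](C(C)C)(C(C)C)C(C)C)c1
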